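All runs are simulated with constants of no real substance; the scatter is artificial.

Late in Thursday's run, at 4.00 min, 71 % of the electrophile still stands. Saturday's run, with 130 mM of free base, reads 69 % at the same time, a difference of 2 percentage points against a scatter of 1.5 points, so I carry no term for the base.

| flask | electrophile | nucleophile | free base | remark | time |
|---|---|---|---|---|---|
| Thursday's | 20 mM | 16 mM | 84 mM | run made earlier |  |
| Saturday's | 20 mM | 16 mM | 130 mM | run made earlier |  |
| Friday's | 10 mM | 16 mM | 60 mM | run made earlier |  |
| flask | 20 mM | 16.0 mM | 60.0 mM |  | 5.0 min |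

| run | time / min | electrophile / % | target / % |
|---|---|---|---|
| Thursday's | 0.333 | 95 | 3 |
| Thursday's | 0.500 | 96 | 3 |
| Thursday's | 0.833 | 91 | 5 |
| Thursday's | 1.33 | 88 | 8 |
| Thursday's | 2.50 | 81 | 9 |
| Thursday's | 4.00 | 71 | 13 |
| Saturday's | 0.667 | 92 | 5 |
| Saturday's | 1.33 | 87 | 9 |
| Saturday's | 2.00 | 80 | 10 |
| Saturday's | 2.50 | 78 | 13 |
| Saturday's | 3.00 | 74 | 12 |
| Saturday's | 4.00 | 69 | 11 |
| Friday's | 0.833 | 91 | 4 |
| Friday's | 1.50 | 87 | 10 |
| Friday's | 2.50 | 76 | 11 |
| Friday's | 3.00 | 76 | 12 |
| Friday's | 4.00 | 70 | 11 |

(readings scatter by 1.5 percentage points)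

- part of the electrophile that has reacted at 5.0 min
- share of the unused nucleophile that is free and not bound as protonated nucleophile, at 5.0 min

- percent here means electrophile units held: one idle adduct counts as two
- what is said of target includes idle adduct
- what may be going on: nucleophile + acid set free <-> protonated nucleophile; electrophile + nucleophile -> acid set free + target; acid set free + free base <-> salt of the base; target -> over-reaction product; electrophile + target <-> idle adduct
- in an amount of target, one idle adduct counts as one target
- what has gone from electrophile into another species counts as reacted, even if it can come back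
- the earlier runs do not show how much of nucleophile is bound; that part of a forecast is a guess

I replace the falling c(nucleophile) by its mean: the charge minus 0.5 of the electrophile lost, taking one nucleophile per electrophile. Thursday's reading then gives the mean-nucleophile constant k̄, the pseudo-first-order loss rate of electrophile per mM of mean nucleophile:

mean c(nucleophile) = 16 mM − 0.5 · 5.80 mM = 13.1 mM

k̄ = −ln(71 %) / (4.00 min · 13.1 mM) = 0.00654 mM⁻¹ min⁻¹

In the flask's first instants, c(nucleophile) stands at 16.0 mM, and the electrophile's lifetime at that level is 9.56 min, a factor of 1.91 above the 5.0 min asked, so I expect the curve to bend, and the mean is a rough stand-in for it. In the middle, acid set free meets 60.0 mM of free base and may bind nucleophile; the readings do not show how much. Towards the end, Saturday's run reads target at 13 % at 2.50 min and 11 % at 4.00 min, while its electrophile goes from 78 % to 69 %. The flask has Thursday's electrophile and nucleophile, so I scale Thursday's loss by time: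

loss ≈ 7.25 mM, mean c(nucleophile) = 12.4 mM

c = 33.3 %

That c means a loss of 6.65 mM, which moves the mean by 0.299 mM out of 12.4 mM.

The forecast says 34 % and 88 %, above my c, and holds that “the lack of any base effect suggests nucleophile stays mostly free”.

The flask gives 31.6 % and 71.0 %, 1.7 points below my c and 17 points below the forecast's share.

    nucleophile + acid set free ⇌ protonated nucleophile, settled at all times (K = 3030 M⁻¹)
    electrophile + nucleophile → acid set free + target (k = 0.0907 M⁻¹ s⁻¹)
    acid set free + free base ⇌ salt of the base (K = 8500 M⁻¹, k = 1.09 M⁻¹ s⁻¹)
    target → over-reaction product (k = 0.0111 s⁻¹)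
    electrophile + target ⇌ idle adduct, settled at all times (K = 110 M⁻¹)

In the flask, the step from electrophile and nucleophile has 63 % of its turnover behind it at 2.50 min, while the free share of unused nucleophile falls from 95.0 % at 0.500 min to 71.0 %. At 5.00 min, more acid set free sits as protonated nucleophile, 3.24 mM, than as salt of the base, 1.46 mM.

In a neighbouring flask with 4.0 mM of nucleophile, other charges as in the recipe, the loss scales to 1.81 mM and the mean to 3.09 mM, so 0.00654 mM⁻¹ min⁻¹ gives 9.61 %. That flask gives 9.94 %.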